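The readings are simulated on assumed constants; noise was put on by code.

Start from a one-step world, where J simply decays and its curve ends at zero, and test that picture on the noon run.

| flask | E | L | temperature | remark | time |
|---|---|---|---|---|---|
| noon | 29 mM | 87 µM | 90 °C | run made earlier |  |
| eta | 29 mM | 58 µM | 90 °C |  | 40 min |
| gamma | 29 mM | 58 µM | 110 °C |  | 40 min |
| zeta | 29 mM | 58 µM |  | at 110 °C until 12 min, from then on at 90 °C | 40 min |

noon run (percent of the E charged)

| time / min | J / % | G / % |
|---|---|---|
| 0.250 | 24.2 | 0.2 |
| 0.833 | 33.3 | 0.1 |
| 1.33 | 32.0 | 1.5 |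
| 2.00 | 29.1 | 2.5 |
| 3.00 | 27.4 | 3.2 |
| 4.00 | 25.5 | 3.1 |

(readings scatter by 0.5 percentage points)

- what was read earlier has a scatter of 0.5 percentage points, one standard deviation
- the earlier runs do not show what temperature does; that part of a forecast is a guess
- no earlier run changes the charge of L; that part of a forecast is a guess

1. which flask leads in share of J in all that became J or G or Q or D ("all alike" within 1.5 percentage points) (eta / gamma / zeta / all alike)
2. share of J in all that became J or G or Q or D, eta
3. share of J in all that became J or G or Q or D, gamma
4. share of J in all that became J or G or Q or D, zeta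

Rank the rates, fastest first. The top rung is the rise of J under L in the noon run: J reads 24.2% at 0.250 min, against 33.3% at its highest reading, which gives as a rough reading

rise = 5.19 min⁻¹

The next rung is the fall of J in the noon run. Replace each stretch of the curve by its mean fall, placed at the stretch's middle, in fractions of the charge:

from 0.833 min to 2.00 min: 0.0360 min⁻¹
from 2.00 min to 4.00 min: 0.0180 min⁻¹

The fall shrinks to half within 1.58 min, so it dies away at

s = 0.438 min⁻¹

Using the mean for the middle errs by 3.22% of the later fall, less than the scatter does, so treat what follows as a rough reading. Summing the fall still to come after 4.00 min gives 2.66%, so I read J in the noon run as heading for about 22.8%, not zero.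

The lowest rung is G in the noon run, whose mean gain, taken as a rate on the whole charge, reads 0.00775 min⁻¹, far slower than s. I read the noon run as a fast balance (pre-equilibrium) that G slowly drains. Carry the J part, J's level divided by what G has not taken:

f = 0.236

Guessing that L changes speed and not this part, my own reckoning for eta is J = 17.3%. The share in eta divides J by what became product, and that sum is no more than the charge, so I expect the share to stand above this figure for J. I also put eta first, though what heat does is a guess.

The forecast gives eta the lead, with eta 5% (1.5% to 13%), gamma 0.5% and zeta 1.2%: “If decay scales with L, k is about 0.055 per min at 58 µM, leaving about 4% J at 90 °C.” My figure for J in eta stands above the high end of its share.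

The flasks give eta 28.7%, gamma 10.0% and zeta 23.3%, so eta leads.

    E + L ⇌ J + L, rate k1*[E]*[L] forward; the back reaction follows from the equilibrium constant (K = 0.630, k = 19000 L mol⁻¹ min⁻¹, Ea = 59.0 kJ mol⁻¹, ΔH = −90.0 kJ mol⁻¹)
    E ⇌ G (K = 1.60, k = 0.0160 min⁻¹, Ea = 123 kJ mol⁻¹, ΔH = −57.0 kJ mol⁻¹)
    E ⇌ Q (K = 0.900, k = 0.260 min⁻¹, Ea = 97.0 kJ mol⁻¹, ΔH = −24.0 kJ mol⁻¹)
    J + L ⇌ D + L, rate k4*[L]*[J] forward; the back reaction follows from the equilibrium constant (K = 0.100, k = 530 L mol⁻¹ min⁻¹, Ea = 39.0 kJ mol⁻¹, ΔH = −81.0 kJ mol⁻¹)
    (constants at 90 °C)

At 40.0 min, eta still holds E at 31% of the charge. With G at 18.5% in eta, the J part gives 19.2%, and the flask holds J at 19.7%. Zeta held J at 5.76% at 12.0 min, when its hot stretch ended. At 40.0 min its G is 29.8%, so the J part gives 16.5%, and zeta holds J at 17.0%.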